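Read the slopes.

| flask | starting material | partner | free catalyst | impurity | temperature | remark | time |
|---|---|---|---|---|---|---|---|
| Monday's | 0.0050 M | 6 mM | 50 µM | 10 µM | 28 °C | run made earlier |  |
| Thursday's | 0.020 M | 6 mM | 50 µM | 10 µM | 44 °C | run made earlier |  |
| Tuesday's | 0.010 M | 6 mM | 25 µM | 10 µM | 28 °C | run made earlier |  |
| larch | 0.010 M | 6.00 mM | 50 µM | 10 µM |  | at 20 °C throughout | 4.0 min |
| ash | 0.010 M | 6.00 mM | 50 µM | 10 µM |  | at 50 °C until 4.0 min, from then on at 20 °C | 8.0 min |

- Monday's (time / min: target / %): 4.00: 6.6; 8.00: 13.7; 12.0: 19.9; 15.0: 24.0; 20.0: 34.4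
- Thursday's (time / min: target / %): 1.33: 2.0; 2.50: 4.8; 4.00: 6.1; 5.00: 7.4; 6.00: 9.0
- Tuesday's (time / min: target / %): 1.33: 1.7; 3.00: 1.6; 6.00: 2.2; 8.00: 3.1; 20.0: 7.4

(scatter of a reading: 1 percentage point)

1. which one finishes higher in amount of target, in percent of the starting material charged ("neither" within 2 percentage points) (larch / ash / neither)
2. amount of target at the end, in percent of the starting material charged, larch
3. amount of target at the end, in percent of the starting material charged, ash



Each earlier run climbs along a line within about its scatter, so freeze the slope. My own assumption is that each impurity takes away one free catalyst, which leaves the charge minus the impurity working. Divide the last reading, as an amount, by its time and by that working catalyst. This gives the turnover frequency, the target made per minute per working catalyst: 2.15 min⁻¹ in Monday's run. Tuesday's run, with twice the starting material and 25 µM of free catalyst, gives 2.47 min⁻¹, close enough for a scatter of 1 percentage point, so hold the frequency independent of starting material. Thursday's run, at 44 °C, gives 7.50 min⁻¹. Take a constant factor per degree: the frequency is 1.15 min⁻¹ at 20 °C and 12.0 min⁻¹ at 50 °C.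

Now draw the curves. With 40.0 µM working, larch rises at 0.0460 mM min⁻¹ and ends at 1.84%. Ash rises at 0.479 mM min⁻¹, ten times as fast, and passes larch's final amount after 0.384 min. Its knee comes at 4.0 min, at 19.2%. Then ash takes larch's slope and ends at 21.0%. That is 2.10 mM of target, a little past the 1.72 mM that Monday's run reached on its line, so draw no level. My reckoning puts ash ahead by 19 points.

The forecast says ash, with 1.7% for larch and 20% for ash, “assuming the catalyst survives”.

The flasks give ash: 1.75% for larch and 19.2% for ash.

    starting material + free catalyst → catalyst intermediate A (k = 292 M⁻¹ s⁻¹, Ea = 36.0 kJ mol⁻¹)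
    partner + catalyst intermediate A → catalyst intermediate B (k = 59.5 M⁻¹ s⁻¹, Ea = 56.0 kJ mol⁻¹)
    catalyst intermediate B → catalyst intermediate C (k = 2.09 s⁻¹, Ea = 80.0 kJ mol⁻¹)
    catalyst intermediate C → free catalyst + target (k = 1.18 s⁻¹, Ea = 78.0 kJ mol⁻¹)
    2 catalyst intermediate B ⇌ resting dimer, settled at all times (K = 6600 M⁻¹, ΔH = −12.0 kJ mol⁻¹)
    free catalyst + impurity → spent catalyst (k = 42000 M⁻¹ s⁻¹, Ea = 36.0 kJ mol⁻¹)
    partner → decomposed reagent (k = 6.68 × 10⁻⁴ s⁻¹, Ea = 94.0 kJ mol⁻¹)
    (constants at 50 °C)

Put larch on the temperature programme of ash, its time kept, and larch goes from 1.75% to 17.9%, a gain of 16 points. Give larch the longer time of ash instead, and larch holds 3.52%. Now take a neighbour of larch kept at 45 °C. The frequency, scaled to that temperature, gives 13.0%, and that neighbour holds 13.3%.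

(Readings and results were computed for an exercise, noise included.)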